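The runs stem from a simulated flask for substances that don't exist; the scatter is artificial.

It is easy to read the substrate that vanishes in the eta run as target, but at 15.0 s 62.2% of the charge has gone and target stands at 30.5%.

| setting | eta | alpha | flask |
|---|---|---|---|
| substrate | 0.050 M | 0.050 M | 0.050 M |
| coupling partner | 0.0475 M | 0.071 M | 0.0475 M |
| temperature | 80 °C | 86 °C | 80 °C |
| remark | the very flask that is asked about, followed so far | run made earlier |  |
| time |  |  | 3.0 min |

- eta (time / s: target / %, substrate / %): 15.0: 30.5, 37.8; 30.0: 34.9, 16.6; 50.0: 34.2, 6.6; 60.0: 34.5, 3.9; 80.0: 31.2, 1.9; 90.0: 31.3, 1.0; 120: 27.2, 0.4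
- alpha (time / s: target / %, substrate / %): 10.0: 37.5, 31.0; 15.0: 40.0, 19.1; 25.0: 41.9, 8.1; 40.0: 39.0, 2.2; 50.0: 36.1, 1.6; 80.0: 32.9, 0; 120: 31.5, 0.5

(each reading ± 0.5 percentage points)

- target, in percent of the substrate first charged, at 3.0 min
- the remedy with the largest gain of target, or "none" below 2 percentage points (west / south-east / north-east / north / none)
- target present, with what was taken out counted in, in percent of the substrate first charged, after west
- target present, with what was taken out counted in, in percent of the substrate first charged, after south-east

- west: at 3.0 min take out 90% of the target then present, then wait 50 s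
- south-east: change nothing and wait 50 s more
- north-east: at 3.0 min add coupling partner, 50.0% of the amount charged, then wait 50 s
- north: at 3.0 min raise the temperature by 25 K, then wait 50 s

- target that was removed still counts
- what was read earlier has a scatter of 0.5 percentage points, one standard deviation
- additions bring no volume worth counting

From that first eta reading I take N = 0.962, the split number, target found per unit of substrate gone elsewhere, a selectivity factor as read. The symmetric case, N = 1, is the zero of the scale: substrate divides evenly, and above it coupling wins. The share reaching target is N/(1 + N), here 49.0%.

If the loss needs no coupling partner, N at fixed temperature grows with [coupling partner], so the alpha charge at the eta temperature should show 1.44. The first reading of the alpha run gives 1.19, which is less, at 86 °C rather than 80 °C. One number does not carry from the eta run to the alpha run, so I use it for this flask, at the temperature of the eta run.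

Target then falls in the eta run, to 27.2% at 120 s, and levels in the alpha run. I apply the symmetric case again, to what target keeps of its share, so I commit to 24.5% in this flask, half of that share. The alpha run ends at 0.580 of its own share, so my figure may be low. N does not rank the remedies, but substrate in the eta run already reads 0.4% at 120 s, far less than the 37.8% of the first reading, and north-east acts later, at 3.0 min, so I expect little from it.

The forecast gives 26%, above mine, and chooses west, with 34.5% after west and 25.8% after south-east: “This rests on the inferred reversibility.”

This flask gives 25.4%; north gains 8.3 percentage points, more than west's 5 points, and north-east −1 point, with 30.3% after west and 24.3% after south-east.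

    substrate + coupling partner → target (k = 1.00 M⁻¹ s⁻¹, Ea = 53.0 kJ mol⁻¹)
    substrate → side product (k = 0.0310 s⁻¹, Ea = 84.0 kJ mol⁻¹)
    2 coupling partner → self-condensation product A (k = 0.190 M⁻¹ s⁻¹, Ea = 65.0 kJ mol⁻¹)
    target ⇌ isomer of the product (K = 1.00, k = 0.00750 s⁻¹, Ea = 94.0 kJ mol⁻¹, ΔH = −42.0 kJ mol⁻¹)
    2 substrate → self-condensation product B (k = 0.00140 M⁻¹ s⁻¹, Ea = 93.0 kJ mol⁻¹)
    (constants at 80 °C)

At the start of this flask, coupling runs 1.53 times as fast as the step to side product. With coupling partner at 47.8% at 0.300 min, that ratio is 0.733. At 3.00 min, target and isomer of the product hold 46.7% against side product 53.2%, an N of 0.878. Scaled to the neighbour charged with 0.12 M, N becomes 2.43, and that neighbour stands at 2.36.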